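The flavone is disconnected across ring C at O1–C8a, C4a–C4 and O1–C2. Ring A bears the ring oxygen O1 on C8a and the C4 carbonyl on the adjacent C4a; this ortho-oxy aryl ketone motif is what results when a benzyne inserts into the C–O bond of a carboxylic acid. Fluoride therefore releases 3-benzyloxy-5-methoxybenzyne from its ortho-silylaryl triflate in the presence of the ring B arylpropiolic acid. Carboxylate addition, oxygen-to-carbon acyl shift and oxa-Michael closure of ring C follow in one pot. The lone C5 methoxy beside the aryne sets the orientation, so C8 enters as C–H and is oxygenated afterwards by bromination and copper-mediated methoxylation, before global hydrogenolysis.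

Key step: step 12

**Ring A aryne precursor**

Step 1
Reactants: 1 phloroglucinol (benzene-1,3,5-triol)
Product: 2 5-(benzyloxy)benzene-1,3-diol
Conditions: 1 (1.5 equiv), NaH (1.0 equiv), BnBr (1.0 equiv), DMF, 0 °C to rt
Reagents that add atoms: benzyl bromide, BrCc1ccccc1
Why: Williamson etherification under statistical control, in which excess triol and one equivalent of base in DMF should favour the mono-O-benzyl ether, separable from recovered 1 and higher ethers by chromatography.

Step 2
Reactants: 2 5-(benzyloxy)benzene-1,3-diol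
Product: 3 5-(benzyloxy)-1,3-phenylene bis(N,N-diethylcarbamate)
Conditions: ClCONEt2 (2.5 equiv), K2CO3, MeCN, reflux
Reagents that add atoms: N,N-diethylcarbamoyl chloride, CCN(CC)C(Cl)=O
Why: O-acylation of both phenoxides (carbamate formation) should be exhaustive and places the strongest oxygen-based directing groups on the two oxygens that flank C2.

Step 3
Reactants: 3 5-(benzyloxy)-1,3-phenylene bis(N,N-diethylcarbamate)
Product: 5 5-(benzyloxy)-2-(trimethylsilyl)-1,3-phenylene bis(N,N-diethylcarbamate), via 2-lithio bis-carbamate 4 (not isolated)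
Conditions: s-BuLi, TMEDA, THF, −78 °C; then Me3SiCl, −78 °C to rt
Reagents that add atoms: chlorotrimethylsilane, C[Si](C)(C)Cl
Why: Directed ortho-metalation, in which the C–H between the two carbamates is the most acidic and doubly coordinated site, so lithiation there at −78 °C should outpace benzylic deprotonation and carbamoyl migration before the silyl chloride quench.

Step 4
Reactants: 5 5-(benzyloxy)-2-(trimethylsilyl)-1,3-phenylene bis(N,N-diethylcarbamate)
Product: 6 5-(benzyloxy)-2-(trimethylsilyl)benzene-1,3-diol
Conditions: LiAlH4, THF, 0 °C to reflux; aq. potassium sodium tartrate work-up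
Reagents that add atoms: none
Why: Hydride reduction of aryl carbamates should release both phenols while the benzyl ether and the C–Si bond are inert, and the near-neutral work-up avoids ipso-protodesilylation of the electron-rich arylsilane.

Step 5
Reactants: 6 5-(benzyloxy)-2-(trimethylsilyl)benzene-1,3-diol
Product: 7 5-(benzyloxy)-3-methoxy-2-(trimethylsilyl)phenol
Conditions: MeI (0.95 equiv), K2CO3 (1.0 equiv), acetone, rt
Reagents that add atoms: iodomethane, CI
Why: Williamson mono-methylation of a diol whose two hydroxyls are symmetry-equivalent can give only one mono-ether, which should be separable from recovered 6 and the diether.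

Step 6
Reactants: 7 5-(benzyloxy)-3-methoxy-2-(trimethylsilyl)phenol
Product: 8 5-(benzyloxy)-3-methoxy-2-(trimethylsilyl)phenyl trifluoromethanesulfonate
Conditions: PhNTf2, DBU, MeCN, rt
Reagents that add atoms: N-phenylbis(trifluoromethanesulfonimide), O=S(=O)(N(c1ccccc1)S(=O)(=O)C(F)(F)F)C(F)(F)F
Why: O-sulfonylation of the phenoxide with a mild triflyl donor under amine base should give the aryl triflate without the strong acid that could cleave the aryl–silicon bond.

**Ring B arylpropiolic acid**

Step 7
Reactants: 9 3,5-dihydroxy-4-methoxybenzoic acid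
Product: 10 benzyl 3,5-bis(benzyloxy)-4-methoxybenzoate
Conditions: BnBr (3.5 equiv), K2CO3, DMF, 60 °C
Reagents that add atoms: benzyl bromide, BrCc1ccccc1
Why: Williamson etherification of both phenols and SN2 esterification of the carboxylate should proceed together with excess benzyl bromide.

Step 8
Reactants: 10 benzyl 3,5-bis(benzyloxy)-4-methoxybenzoate
Product: 11 [3,5-bis(benzyloxy)-4-methoxyphenyl]methanol
Conditions: LiAlH4, THF, 0 °C to rt
Reagents that add atoms: none
Why: Hydride reduction of the ester to the benzylic alcohol leaves aryl benzyl and methyl ethers untouched.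

Step 9
Reactants: 11 [3,5-bis(benzyloxy)-4-methoxyphenyl]methanol
Product: 12 3,5-bis(benzyloxy)-4-methoxybenzaldehyde
Conditions: activated MnO2, CH2Cl2, rt
Reagents that add atoms: none
Why: Heterogeneous MnO2 oxidation is selective for benzylic alcohols and should stop at the aldehyde.

Step 10
Reactants: 12 3,5-bis(benzyloxy)-4-methoxybenzaldehyde
Product: 13 1,3-bis(benzyloxy)-5-(2,2-dibromoethenyl)-2-methoxybenzene
Conditions: CBr4, PPh3, CH2Cl2, 0 °C
Reagents that add atoms: carbon tetrabromide, BrC(Br)(Br)Br
Why: Corey–Fuchs dibromo-olefination, a Wittig-type reaction of the ylide formed in the flask, is reliable for electron-rich benzaldehydes.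

Step 11
Reactants: 13 1,3-bis(benzyloxy)-5-(2,2-dibromoethenyl)-2-methoxybenzene
Product: 15 3-[3,5-bis(benzyloxy)-4-methoxyphenyl]prop-2-ynoic acid, via lithium acetylide 14 (not isolated)
Conditions: n-BuLi (2.2 equiv), THF, −78 °C; then CO2, −78 °C to rt; 1 M HCl
Reagents that add atoms: carbon dioxide, O=C=O
Why: Second stage of the Corey–Fuchs sequence, in which elimination and bromine–lithium exchange give the lithium acetylide, whose carboxylation and acidification should give the arylpropiolic acid.

**Key step and end game**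

Step 12
Reactants: 8 5-(benzyloxy)-3-methoxy-2-(trimethylsilyl)phenyl trifluoromethanesulfonate; 15 3-[3,5-bis(benzyloxy)-4-methoxyphenyl]prop-2-ynoic acid
Product: 18 7-(benzyloxy)-2-[3,5-bis(benzyloxy)-4-methoxyphenyl]-5-methoxy-4H-chromen-4-one, via 3-benzyloxy-5-methoxybenzyne 16 (not isolated), via cesium ortho-acylphenoxide 17 (not isolated)
Conditions: 8 (1.5 equiv), CsF (4 equiv), THF, 125 °C, sealed tube
Reagents that add atoms: none
Why: Fluoride attacks silicon of 8 and expels triflate to give aryne 16; the cesium carboxylate of 15 adds through oxygen to C8a, the aryne carbon meta to the methoxy, so the aryl anion develops at C4a beside the inductively stabilising C5 methoxy. That anion attacks the neighbouring ester carbonyl through a four-membered transition state and the acyl group moves from oxygen to carbon (an anionic Fries-type 1,3-shift, net aryne insertion into the acid C–O bond), giving phenoxide 17 with O1–C8a and C4a–C4 in place. Ring C then closes by 6-endo-dig oxa-Michael addition of O1 to the ynone β-carbon C2, and protonation at C3 gives the chromen-4-one; the closest known reaction type is the fluoride-mediated intermolecular C–O addition of carboxylic acids to arynes, which gives ortho-hydroxyaryl ketones and, with arylpropiolic acids, flavones. No stereocentre is formed. The step needs oxygen at C8a and acyl at C4a, which the single methoxy flanking the triple bond secures through aryne distortion and stabilisation of the ortho anion, and this is why C8 carries no substituent at this stage; it also needs acyl transfer to outrun protonation of the aryl anion, which hot aprotic THF favours, and polarity-matched 6-endo closure over 5-exo closure.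

Step 13
Reactants: 18 7-(benzyloxy)-2-[3,5-bis(benzyloxy)-4-methoxyphenyl]-5-methoxy-4H-chromen-4-one
Product: 19 7-(benzyloxy)-2-[3,5-bis(benzyloxy)-4-methoxyphenyl]-8-bromo-5-methoxy-4H-chromen-4-one
Conditions: NBS (1.05 equiv), DMF, 0 °C to rt, dark
Reagents that add atoms: N-bromosuccinimide, O=C1CCC(=O)N1Br
Why: Electrophilic aromatic bromination should occur at C8, which is ortho to O7 and O1 and para to the C5 methoxy on the phloroglucinol-type ring A and less crowded than C6 between two alkoxy groups, while ring B is less activated and conjugated to the enone.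

Step 14
Reactants: 19 7-(benzyloxy)-2-[3,5-bis(benzyloxy)-4-methoxyphenyl]-8-bromo-5-methoxy-4H-chromen-4-one
Product: 20 7-(benzyloxy)-2-[3,5-bis(benzyloxy)-4-methoxyphenyl]-5,8-dimethoxy-4H-chromen-4-one
Conditions: NaOMe (25% in MeOH, excess), CuBr, DMF, 110 °C; dilute HCl work-up
Reagents that add atoms: sodium methoxide, [Na+].[O-]C
Why: Ullmann-type copper-mediated C–O coupling of an aryl bromide with methoxide is an established way to turn 8-bromoflavone ethers into 8-methoxy compounds, the benzyl and methyl ethers being stable to methoxide and any opening of ring C being reversed on acidic work-up.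

Step 15
Reactants: 20 7-(benzyloxy)-2-[3,5-bis(benzyloxy)-4-methoxyphenyl]-5,8-dimethoxy-4H-chromen-4-one
Product: 21 2-(3,5-dihydroxy-4-methoxyphenyl)-7-hydroxy-5,8-dimethoxy-4H-chromen-4-one
Conditions: H2 (1 atm), 10% Pd/C, THF/MeOH, rt
Reagents that add atoms: none
Why: Catalytic hydrogenolysis should cleave the three O-benzyl groups while the aryl methyl ethers, including the Lewis-acid-labile C5 methoxy, and the C2=C3 bond of the flavone remain under one atmosphere of hydrogen.

**Compound list**

1 | phloroglucinol (benzene-1,3,5-triol) | Oc1cc(O)cc(O)c1 | starting material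
2 | 5-(benzyloxy)benzene-1,3-diol | Oc1cc(O)cc(OCc2ccccc2)c1 | intermediate
3 | 5-(benzyloxy)-1,3-phenylene bis(N,N-diethylcarbamate) | CCN(CC)C(=O)Oc1cc(OCc2ccccc2)cc(OC(=O)N(CC)CC)c1 | intermediate
4 | [4-(benzyloxy)-2,6-bis(diethylcarbamoyloxy)phenyl]lithium (not isolated) | [Li]c1c(OC(=O)N(CC)CC)cc(OCc2ccccc2)cc1OC(=O)N(CC)CC | intermediate
5 | 5-(benzyloxy)-2-(trimethylsilyl)-1,3-phenylene bis(N,N-diethylcarbamate) | CCN(CC)C(=O)Oc1cc(OCc2ccccc2)cc(OC(=O)N(CC)CC)c1[Si](C)(C)C | intermediate
6 | 5-(benzyloxy)-2-(trimethylsilyl)benzene-1,3-diol | C[Si](C)(C)c1c(O)cc(OCc2ccccc2)cc1O | intermediate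
7 | 5-(benzyloxy)-3-methoxy-2-(trimethylsilyl)phenol | COc1cc(OCc2ccccc2)cc(O)c1[Si](C)(C)C | intermediate
8 | 5-(benzyloxy)-3-methoxy-2-(trimethylsilyl)phenyl trifluoromethanesulfonate | COc1cc(OCc2ccccc2)cc(OS(=O)(=O)C(F)(F)F)c1[Si](C)(C)C | intermediate
9 | 3,5-dihydroxy-4-methoxybenzoic acid | COc1c(O)cc(C(=O)O)cc1O | starting material
10 | benzyl 3,5-bis(benzyloxy)-4-methoxybenzoate | COc1c(OCc2ccccc2)cc(C(=O)OCc2ccccc2)cc1OCc1ccccc1 | intermediate
11 | [3,5-bis(benzyloxy)-4-methoxyphenyl]methanol | COc1c(OCc2ccccc2)cc(CO)cc1OCc1ccccc1 | intermediate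
12 | 3,5-bis(benzyloxy)-4-methoxybenzaldehyde | COc1c(OCc2ccccc2)cc(C=O)cc1OCc1ccccc1 | intermediate
13 | 1,3-bis(benzyloxy)-5-(2,2-dibromoethenyl)-2-methoxybenzene | COc1c(OCc2ccccc2)cc(C=C(Br)Br)cc1OCc1ccccc1 | intermediate
14 | {[3,5-bis(benzyloxy)-4-methoxyphenyl]ethynyl}lithium (not isolated) | [Li]C#Cc1cc(OCc2ccccc2)c(OC)c(OCc2ccccc2)c1 | intermediate
15 | 3-[3,5-bis(benzyloxy)-4-methoxyphenyl]prop-2-ynoic acid | OC(=O)C#Cc1cc(OCc2ccccc2)c(OC)c(OCc2ccccc2)c1 | intermediate
16 | 5-(benzyloxy)-3-methoxy-1,2-didehydrobenzene (3-benzyloxy-5-methoxybenzyne, not isolated) | COC1=CC(OCc2ccccc2)=CC#C1 | intermediate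
17 | cesium 5-(benzyloxy)-2-{3-[3,5-bis(benzyloxy)-4-methoxyphenyl]prop-2-ynoyl}-3-methoxyphenolate (not isolated) | [Cs+].[O-]c1cc(OCc2ccccc2)cc(OC)c1C(=O)C#Cc1cc(OCc2ccccc2)c(OC)c(OCc2ccccc2)c1 | intermediate
18 | 7-(benzyloxy)-2-[3,5-bis(benzyloxy)-4-methoxyphenyl]-5-methoxy-4H-chromen-4-one | COc1cc(OCc2ccccc2)cc2oc(-c3cc(OCc4ccccc4)c(OC)c(OCc4ccccc4)c3)cc(=O)c12 | intermediate
19 | 7-(benzyloxy)-2-[3,5-bis(benzyloxy)-4-methoxyphenyl]-8-bromo-5-methoxy-4H-chromen-4-one | COc1cc(OCc2ccccc2)c(Br)c2oc(-c3cc(OCc4ccccc4)c(OC)c(OCc4ccccc4)c3)cc(=O)c12 | intermediate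
20 | 7-(benzyloxy)-2-[3,5-bis(benzyloxy)-4-methoxyphenyl]-5,8-dimethoxy-4H-chromen-4-one | COc1cc(OCc2ccccc2)c(OC)c2oc(-c3cc(OCc4ccccc4)c(OC)c(OCc4ccccc4)c3)cc(=O)c12 | intermediate
21 | 2-(3,5-dihydroxy-4-methoxyphenyl)-7-hydroxy-5,8-dimethoxy-4H-chromen-4-one | COc1c(O)cc(-c2cc(=O)c3c(OC)cc(O)c(OC)c3o2)cc1O | target

**Count and risk**

Total step count: 15. Longest linear sequence: 10 steps (steps 1–6 and 12–15, from phloroglucinol).

Steps most likely to fail:

1. Step 12. The aryl anion may be protonated before the acyl shift, so the sequence stops at the aryl ester. The propiolate may also lose CO2 at 125 °C before it is captured. The fallback builds the same ortho-hydroxyaryl ynone by carbonylative Sonogashira annulation; it sets out from 7 and 13 and comes back at 18. ICl in CH2Cl2 at −78 °C should replace the silyl group of 7 by iodine (ipso-iododesilylation) to give 5-(benzyloxy)-2-iodo-3-methoxyphenol F1. Treating 13 with n-BuLi in THF at −78 °C and quenching with aqueous NH4Cl should give 1,3-bis(benzyloxy)-5-ethynyl-2-methoxybenzene F2. F1 and F2 are then heated under CO with PdCl2(PPh3)2 in Et2NH at 120 °C; the acylpalladium species couples with the alkyne and the amine base promotes 6-endo closure to 18.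

2. Step 14. The C–Br bond may be reduced instead of substituted at this doubly ortho-flanked position, and methoxide may open ring C irreversibly. The fallback replaces the C–O coupling by borylation and oxidation; it sets out from 19 and comes back at 20. Miyaura borylation (B2pin2, Pd(OAc)2, SPhos, KOAc, dioxane, 100 °C) should give 7-(benzyloxy)-2-[3,5-bis(benzyloxy)-4-methoxyphenyl]-5-methoxy-8-(4,4,5,5-tetramethyl-1,3,2-dioxaborolan-2-yl)-4H-chromen-4-one F3. Mild oxidation with NaBO3·4H2O in THF/H2O at rt should give 7-(benzyloxy)-2-[3,5-bis(benzyloxy)-4-methoxyphenyl]-8-hydroxy-5-methoxy-4H-chromen-4-one F4. O-methylation with MeI and K2CO3 in acetone then gives 20.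

3. Step 3. The base may deprotonate the benzylic CH2 of the benzyl ether in competition with ring lithiation, or a carbamoyl group may migrate to C2 before the silyl chloride arrives. The fallback replaces deprotonation by halogen–lithium exchange; it sets out from 2 and comes back at 6, bypassing steps 2 to 4. Iodination of 2 with I2 and NaHCO3 in THF/H2O at 0 °C should occur between the two hydroxyls, as it does for resorcinol, to give 5-(benzyloxy)-2-iodobenzene-1,3-diol F5. HMDS at reflux should silylate both hydroxyls to give 5-(benzyloxy)-2-iodo-1,3-bis(trimethylsilyloxy)benzene F6. n-BuLi in THF at −78 °C then effects iodine–lithium exchange, the aryllithium takes a silyl group from a neighbouring oxygen (retro-Brook 1,3-shift), and aqueous work-up removes the remaining O-silyl group to give 6.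

Further compounds
F1 | step 12 | 5-(benzyloxy)-2-iodo-3-methoxyphenol | COc1cc(OCc2ccccc2)cc(O)c1I
F2 | step 12 | 1,3-bis(benzyloxy)-5-ethynyl-2-methoxybenzene | C#Cc1cc(OCc2ccccc2)c(OC)c(OCc2ccccc2)c1
F3 | step 14 | 7-(benzyloxy)-2-[3,5-bis(benzyloxy)-4-methoxyphenyl]-5-methoxy-8-(4,4,5,5-tetramethyl-1,3,2-dioxaborolan-2-yl)-4H-chromen-4-one | COc1cc(OCc2ccccc2)c(B3OC(C)(C)C(C)(C)O3)c2oc(-c3cc(OCc4ccccc4)c(OC)c(OCc4ccccc4)c3)cc(=O)c12
F4 | step 14 | 7-(benzyloxy)-2-[3,5-bis(benzyloxy)-4-methoxyphenyl]-8-hydroxy-5-methoxy-4H-chromen-4-one | COc1cc(OCc2ccccc2)c(O)c2oc(-c3cc(OCc4ccccc4)c(OC)c(OCc4ccccc4)c3)cc(=O)c12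
F5 | step 3 | 5-(benzyloxy)-2-iodobenzene-1,3-diol | Oc1cc(OCc2ccccc2)cc(O)c1I
F6 | step 3 | 5-(benzyloxy)-2-iodo-1,3-bis(trimethylsilyloxy)benzene | C[Si](C)(C)Oc1cc(OCc2ccccc2)cc(O[Si](C)(C)C)c1I
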